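**Plan**

- Retrosynthesis: the two 4-hydroxybenzoate C–O bonds are cut first, then the ring A C5–vinyl bond (Mizoroki–Heck), then the C2–C3 bond of the dihydrofuran ring B (carbenoid C–H insertion), then the ring A–C3 bond (aryl iodide/diazoacetate coupling) and the ring A O–CH2 ether bond (Mitsunobu).
- Enabling feature: C3 is benzylic to ring A, bears a carboxyl-level carbon (the later C3 CH2O) and lies 1,5 to the benzylic C2–H of the ring A O–CH2–syringyl ether (syringyl = ring C), so a carbenoid at C3 can insert into that C–H bond.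
- Forward order: the silylated syringyl alcohol and iodinated 4-bromo-2-methoxyphenol are joined as an ether, the diazo ester is installed, and ring B (the only ring made) closes by C–H insertion. The C5 side chain is then attached, both esters are reduced, the diol is acylated twice and all silyl groups are removed.
- Stereochemistry: C2 (S) comes from the chiral dirhodium catalyst in the insertion; C3 (R in the target) comes from base epimerisation of the kinetic cis ester to the trans ester; the E alkene comes from the Heck reaction.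

Key step: step 6

Assumption: Rh2(S-PTTL)4 is taken to give the (2R)-cis esters in this substrate class, so the (R)-ligand catalyst Rh2(R-PTTL)4 (commercial, or from Rh2(OAc)4 and N-phthaloyl-(R)-tert-leucine by ligand exchange) is used for the (2S) series; were the sense of induction the opposite, the (S)-ligand catalyst would take its place.

**Step 1**
Reactants: 1 syringaldehyde
Product: 2 3,5-dimethoxy-4-(triisopropylsilyloxy)benzaldehyde
Conditions: TIPSCl (1.2 equiv), imidazole (2.5 equiv), DMF, rt → 40 °C
Reagents that add atoms: triisopropylsilyl chloride, CC(C)[Si](Cl)(C(C)C)C(C)C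
Why: Imidazole-promoted silylation of the acidic phenol leaves the aldehyde untouched, and the bulky silyl ether flanked by two methoxy groups is chosen to survive the later amine bases, hydride and warm palladium steps.

**Step 2**
Reactants: 2 3,5-dimethoxy-4-(triisopropylsilyloxy)benzaldehyde
Product: 3 [3,5-dimethoxy-4-(triisopropylsilyloxy)phenyl]methanol
Conditions: NaBH4 (0.6 equiv), THF/MeOH, 0 °C
Reagents that add atoms: none
Why: Borohydride 1,2-reduction of an aryl aldehyde to the benzylic alcohol is chemoselective and the aryl silyl ether is inert at 0 °C.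

**Step 3**
Reactants: 4 4-bromo-2-methoxyphenol
Product: 5 4-bromo-2-iodo-6-methoxyphenol
Conditions: NIS (1.05 equiv), p-TsOH (10 mol%), MeCN, 0 °C → rt
Reagents that add atoms: N-iodosuccinimide, O=C1CCC(=O)N1I
Why: In this electrophilic aromatic iodination the free hydroxyl is the strongest director, and with its para position blocked by bromine and one ortho position by the methoxy group, iodine should enter the remaining ortho position.

**Step 4**
Reactants: 5 4-bromo-2-iodo-6-methoxyphenol; 3 [3,5-dimethoxy-4-(triisopropylsilyloxy)phenyl]methanol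
Product: 6 5-bromo-2-{[3,5-dimethoxy-4-(triisopropylsilyloxy)benzyl]oxy}-1-iodo-3-methoxybenzene
Conditions: PPh3 (1.3 equiv), DIAD (1.3 equiv), THF, 0 °C → rt
Reagents that add atoms: none
Why: Mitsunobu etherification, in which the halogen-acidified phenol protonates the betaine and its phenoxide displaces the oxyphosphonium of the primary benzylic alcohol; no stereocentre is involved and no labile benzylic halide has to be handled.

**Step 5**
Reactants: 6 5-bromo-2-{[3,5-dimethoxy-4-(triisopropylsilyloxy)benzyl]oxy}-1-iodo-3-methoxybenzene; 7 ethyl diazoacetate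
Product: 8 ethyl 2-(5-bromo-2-{[3,5-dimethoxy-4-(triisopropylsilyloxy)benzyl]oxy}-3-methoxyphenyl)-2-diazoacetate
Conditions: Pd(PPh3)4 (5 mol%), Ag2CO3 (0.5 equiv), Et3N (1.3 equiv), toluene, rt, dark
Reagents that add atoms: none
Why: Palladium-catalysed cross-coupling of an aryl iodide with the C–H bond of a diazoacetate with retention of the diazo group, in which zerovalent palladium adds to the C–I bond far faster than to the C–Br bond at room temperature and base-assisted palladation of the diazo ester followed by reductive elimination gives the aryldiazoacetate.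

**Step 6**
Reactants: 8 ethyl 2-(5-bromo-2-{[3,5-dimethoxy-4-(triisopropylsilyloxy)benzyl]oxy}-3-methoxyphenyl)-2-diazoacetate
Product: 9 ethyl (2S,3R)-5-bromo-2-[3,5-dimethoxy-4-(triisopropylsilyloxy)phenyl]-7-methoxy-2,3-dihydro-1-benzofuran-3-carboxylate (cis)
Conditions: Rh2(R-PTTL)4 (1 mol%), toluene, −60 °C, slow addition of 8
Reagents that add atoms: none
Why: Rh2(R-PTTL)4 expels N2 from 8 to give a rhodium-bound donor/acceptor carbenoid at C3, which inserts into the benzylic C–H bond of the ArO–CH2–syringyl group through a concerted, asynchronous three-centre transition state with hydride-transfer character, forming the C2–C3 bond; the closest known reaction type is the enantioselective intramolecular C–H insertion of 2-(benzyloxy)aryl diazoacetates catalysed by chiral dirhodium tetracarboxylates. Ring B closes by 1,5-insertion, that is, five-membered ring formation in which the carbenoid carbon bonds to the carbon five atoms away. C2 is set by the chiral pocket of the four phthalimido-tert-leucinate ligands, which selects one of the two enantiotopic benzylic hydrogens and so fixes the S configuration. C3 is set by the geometry of the same transition state, in which aryl group and ester end up cis as the kinetic outcome; this centre is corrected in step 7, so only C2 has to be right here. The step needs C–H insertion to win over carbene dimerisation, oxonium ylide formation and attack on the electron-rich ring C: the C–H bond is doubly activated (alpha to oxygen and benzylic to the syringyl ring) and sits 1,5 to the carbenoid, an ylide would require a four-membered ring, and the aryl- and ester-stabilised carbenoid is selective enough at −60 °C under slow addition.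

**Step 7**
Reactants: 9 ethyl (2S,3R)-5-bromo-2-[3,5-dimethoxy-4-(triisopropylsilyloxy)phenyl]-7-methoxy-2,3-dihydro-1-benzofuran-3-carboxylate (cis)
Product: 10 ethyl (2S,3S)-5-bromo-2-[3,5-dimethoxy-4-(triisopropylsilyloxy)phenyl]-7-methoxy-2,3-dihydro-1-benzofuran-3-carboxylate (trans)
Conditions: DBU (1.0 equiv), MeCN/THF, 40 °C
Reagents that add atoms: none
Why: Base-mediated epimerisation through the ester enolate at the benzylic C3 should relax the cis ester to the thermodynamically preferred trans ester, while C2 is retained because it is not acidic, ring opening by beta-elimination would be a disfavoured reverse 5-endo-trig process, and the silyl-capped phenol cannot open the ring through a quinone methide.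

**Step 8**
Reactants: 10 ethyl (2S,3S)-5-bromo-2-[3,5-dimethoxy-4-(triisopropylsilyloxy)phenyl]-7-methoxy-2,3-dihydro-1-benzofuran-3-carboxylate (trans); 11 ethyl acrylate
Product: 12 ethyl (2S,3S)-2-[3,5-dimethoxy-4-(triisopropylsilyloxy)phenyl]-5-[(E)-3-ethoxy-3-oxoprop-1-en-1-yl]-7-methoxy-2,3-dihydro-1-benzofuran-3-carboxylate
Conditions: Pd2(dba)3 (2 mol%), [HP(t-Bu)3]BF4 (8 mol%), Cy2NMe (1.5 equiv), 1,4-dioxane, 70 °C
Reagents that add atoms: none
Why: Mizoroki–Heck reaction, in which the zerovalent palladium–tri-tert-butylphosphine catalyst adds to the electron-rich C–Br bond and syn carbopalladation of the acrylate followed by syn beta-hydride elimination gives the E cinnamate; the C3 ester is already the thermodynamic epimer, so the amine base cannot erode it.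

**Step 9**
Reactants: 12 ethyl (2S,3S)-2-[3,5-dimethoxy-4-(triisopropylsilyloxy)phenyl]-5-[(E)-3-ethoxy-3-oxoprop-1-en-1-yl]-7-methoxy-2,3-dihydro-1-benzofuran-3-carboxylate
Product: 13 (E)-3-[(2S,3R)-2-[3,5-dimethoxy-4-(triisopropylsilyloxy)phenyl]-3-(hydroxymethyl)-7-methoxy-2,3-dihydro-1-benzofuran-5-yl]prop-2-en-1-ol
Conditions: i-Bu2AlH (6 equiv), CH2Cl2, −78 → −20 °C; aq. potassium sodium tartrate work-up
Reagents that add atoms: none
Why: Diisobutylaluminium hydride reduces the saturated and the alpha,beta-unsaturated ester to primary alcohols by 1,2-addition without conjugate reduction and without touching either stereocentre (the C3 descriptor changes from S to R only through the priority rules).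

**Step 10**
Reactants: 14 4-hydroxybenzoic acid
Product: 16 4-(tert-butyldimethylsilyloxy)benzoic acid, via tert-butyldimethylsilyl 4-(tert-butyldimethylsilyloxy)benzoate 15 (not isolated)
Conditions: TBSCl (2.3 equiv), imidazole (5 equiv), DMF, rt; then AcOH/THF/H2O (3:1:1), rt
Reagents that add atoms: tert-butyldimethylsilyl chloride, CC(C)(C)[Si](C)(C)Cl
Why: Silylation of both acidic OH groups followed by selective hydrolysis of the far more labile silyl ester in aqueous acetic acid should leave the aryl silyl ether in place.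

**Step 11**
Reactants: 13 (E)-3-[(2S,3R)-2-[3,5-dimethoxy-4-(triisopropylsilyloxy)phenyl]-3-(hydroxymethyl)-7-methoxy-2,3-dihydro-1-benzofuran-5-yl]prop-2-en-1-ol; 16 4-(tert-butyldimethylsilyloxy)benzoic acid (2.4 equiv)
Product: 17 [(2S,3R)-5-[(E)-3-{[4-(tert-butyldimethylsilyloxy)benzoyl]oxy}prop-1-en-1-yl]-2-[3,5-dimethoxy-4-(triisopropylsilyloxy)phenyl]-7-methoxy-2,3-dihydro-1-benzofuran-3-yl]methyl 4-(tert-butyldimethylsilyloxy)benzoate
Conditions: DCC (2.6 equiv), DMAP (0.3 equiv), CH2Cl2, 0 °C → rt
Reagents that add atoms: none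
Why: Steglich esterification, in which the O-acylisourea is intercepted by DMAP and the acylpyridinium acylates both unhindered primary alcohols under neutral conditions that leave the silyl ethers and the stereocentres alone.

**Step 12**
Reactants: 17 [(2S,3R)-5-[(E)-3-{[4-(tert-butyldimethylsilyloxy)benzoyl]oxy}prop-1-en-1-yl]-2-[3,5-dimethoxy-4-(triisopropylsilyloxy)phenyl]-7-methoxy-2,3-dihydro-1-benzofuran-3-yl]methyl 4-(tert-butyldimethylsilyloxy)benzoate
Product: 18 quiquesetinerviusin B, [(2S,3R)-2-(4-hydroxy-3,5-dimethoxyphenyl)-5-[(E)-3-(4-hydroxybenzoyloxy)prop-1-en-1-yl]-7-methoxy-2,3-dihydro-1-benzofuran-3-yl]methyl 4-hydroxybenzoate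
Conditions: Bu4NF (4 equiv), AcOH (4 equiv), THF, 0 °C → rt
Reagents that add atoms: none
Why: Fluoride-mediated cleavage of the three aryl silyl ethers is driven by Si–F bond formation, and the acetic acid buffer protonates the phenoxides as they form so that the two benzoate esters, the allylic ester and the dihydrobenzofuran should survive.

**Compound list**

1 | syringaldehyde | COc1cc(C=O)cc(OC)c1O | starting material
2 | 3,5-dimethoxy-4-(triisopropylsilyloxy)benzaldehyde | COc1cc(C=O)cc(OC)c1O[Si](C(C)C)(C(C)C)C(C)C | intermediate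
3 | [3,5-dimethoxy-4-(triisopropylsilyloxy)phenyl]methanol | COc1cc(CO)cc(OC)c1O[Si](C(C)C)(C(C)C)C(C)C | intermediate
4 | 4-bromo-2-methoxyphenol | COc1cc(Br)ccc1O | starting material
5 | 4-bromo-2-iodo-6-methoxyphenol | COc1cc(Br)cc(I)c1O | intermediate
6 | 5-bromo-2-{[3,5-dimethoxy-4-(triisopropylsilyloxy)benzyl]oxy}-1-iodo-3-methoxybenzene | COc1cc(Br)cc(I)c1OCc1cc(OC)c(O[Si](C(C)C)(C(C)C)C(C)C)c(OC)c1 | intermediate
7 | ethyl diazoacetate | CCOC(=O)C=[N+]=[N-] | starting material
8 | ethyl 2-(5-bromo-2-{[3,5-dimethoxy-4-(triisopropylsilyloxy)benzyl]oxy}-3-methoxyphenyl)-2-diazoacetate | CCOC(=O)C(=[N+]=[N-])c1cc(Br)cc(OC)c1OCc1cc(OC)c(O[Si](C(C)C)(C(C)C)C(C)C)c(OC)c1 | intermediate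
9 | ethyl (2S,3R)-5-bromo-2-[3,5-dimethoxy-4-(triisopropylsilyloxy)phenyl]-7-methoxy-2,3-dihydro-1-benzofuran-3-carboxylate (cis) | COc1cc([C@H]2Oc3c(OC)cc(Br)cc3[C@H]2C(=O)OCC)cc(OC)c1O[Si](C(C)C)(C(C)C)C(C)C | intermediate
10 | ethyl (2S,3S)-5-bromo-2-[3,5-dimethoxy-4-(triisopropylsilyloxy)phenyl]-7-methoxy-2,3-dihydro-1-benzofuran-3-carboxylate (trans) | COc1cc([C@H]2Oc3c(OC)cc(Br)cc3[C@@H]2C(=O)OCC)cc(OC)c1O[Si](C(C)C)(C(C)C)C(C)C | intermediate
11 | ethyl acrylate | C=CC(=O)OCC | starting material
12 | ethyl (2S,3S)-2-[3,5-dimethoxy-4-(triisopropylsilyloxy)phenyl]-5-[(E)-3-ethoxy-3-oxoprop-1-en-1-yl]-7-methoxy-2,3-dihydro-1-benzofuran-3-carboxylate | COc1cc([C@H]2Oc3c(OC)cc(/C=C/C(=O)OCC)cc3[C@@H]2C(=O)OCC)cc(OC)c1O[Si](C(C)C)(C(C)C)C(C)C | intermediate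
13 | (E)-3-[(2S,3R)-2-[3,5-dimethoxy-4-(triisopropylsilyloxy)phenyl]-3-(hydroxymethyl)-7-methoxy-2,3-dihydro-1-benzofuran-5-yl]prop-2-en-1-ol | COc1cc([C@H]2Oc3c(OC)cc(/C=C/CO)cc3[C@@H]2CO)cc(OC)c1O[Si](C(C)C)(C(C)C)C(C)C | intermediate
14 | 4-hydroxybenzoic acid | OC(=O)c1ccc(O)cc1 | starting material
15 | tert-butyldimethylsilyl 4-(tert-butyldimethylsilyloxy)benzoate (not isolated) | CC(C)(C)[Si](C)(C)Oc1ccc(cc1)C(=O)O[Si](C)(C)C(C)(C)C | intermediate
16 | 4-(tert-butyldimethylsilyloxy)benzoic acid | CC(C)(C)[Si](C)(C)Oc1ccc(cc1)C(=O)O | intermediate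
17 | [(2S,3R)-5-[(E)-3-{[4-(tert-butyldimethylsilyloxy)benzoyl]oxy}prop-1-en-1-yl]-2-[3,5-dimethoxy-4-(triisopropylsilyloxy)phenyl]-7-methoxy-2,3-dihydro-1-benzofuran-3-yl]methyl 4-(tert-butyldimethylsilyloxy)benzoate | COc1cc([C@H]2Oc3c(OC)cc(/C=C/COC(=O)c4ccc(O[Si](C)(C)C(C)(C)C)cc4)cc3[C@@H]2COC(=O)c2ccc(O[Si](C)(C)C(C)(C)C)cc2)cc(OC)c1O[Si](C(C)C)(C(C)C)C(C)C | intermediate
18 | quiquesetinerviusin B | COc1cc([C@H]2Oc3c(OC)cc(/C=C/COC(=O)c4ccc(O)cc4)cc3[C@@H]2COC(=O)c2ccc(O)cc2)cc(OC)c1O | target

**Step count**

Total: 12 steps. Longest linear sequence: 10 steps (steps 1, 2, 4, 5, 6, 7, 8, 9, 11, 12, from syringaldehyde).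

**Steps most likely to fail**

1. Step 6. The methoxy group ortho to the benzyloxy ether, absent from the closest precedents, may change the conformation of the O–CH2 group in the catalyst pocket. The two enantiotopic benzylic hydrogens would then be poorly discriminated, and carbene dimerisation could compete at low temperature. Fallback: setting out from 8, the insertion would be run with the achiral catalyst Rh2(OAc)4 in CH2Cl2 at rt, which should give the racemic cis ester F1. DBU in MeCN/THF should then convert it into the racemic trans ester F2. Preparative HPLC on a cellulose tris(3,5-dimethylphenylcarbamate) stationary phase would separate the enantiomers, and the (2S,3S) enantiomer is compound 10, where the route is rejoined. The absolute configuration of the collected enantiomer would be assigned by anomalous dispersion X-ray analysis using the bromine atom.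

2. Step 5. Oxidative addition at the ortho-alkoxy, electron-rich C–I bond may be slow relative to palladium-induced decomposition of the diazo ester, or the diazo group may be lost from the product on the metal. Fallback: setting out from 6, iodine–magnesium exchange (i-PrMgCl·LiCl, THF, −40 °C, selective for iodine over bromine) should give the arylmagnesium chloride F3. Addition of this to excess diethyl oxalate at −78 °C should give the alpha-keto ester F4. Condensation with p-toluenesulfonyl hydrazide (toluene, 60 °C) should give the tosylhydrazone F5, and DBU in CH2Cl2 at rt (Bamford–Stevens elimination of sulfinate) should deliver compound 8, where the route is rejoined.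

3. Step 8. Oxidative addition at the electron-rich C–Br bond may be sluggish, leading to protodebromination, and prolonged heating with base could erode material through C3. Fallback: setting out from 10, reduction with i-Bu2AlH (CH2Cl2, −78 °C) should give the bromo alcohol F6. Suzuki–Miyaura coupling of this with commercial (E)-3-(4,4,5,5-tetramethyl-1,3,2-dioxaborolan-2-yl)prop-2-en-1-ol (Pd(dppf)Cl2, K3PO4, dioxane/H2O, 80 °C) should give diol 13 directly, where the route is rejoined.

**Further compounds**

F1 | step 6 | racemic ethyl (2S*,3R*)-5-bromo-2-[3,5-dimethoxy-4-(triisopropylsilyloxy)phenyl]-7-methoxy-2,3-dihydro-1-benzofuran-3-carboxylate (cis, both enantiomers) | COc1cc([C@H]2Oc3c(OC)cc(Br)cc3[C@H]2C(=O)OCC)cc(OC)c1O[Si](C(C)C)(C(C)C)C(C)C.COc1cc([C@@H]2Oc3c(OC)cc(Br)cc3[C@@H]2C(=O)OCC)cc(OC)c1O[Si](C(C)C)(C(C)C)C(C)C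
F2 | step 6 | racemic ethyl (2S*,3S*)-5-bromo-2-[3,5-dimethoxy-4-(triisopropylsilyloxy)phenyl]-7-methoxy-2,3-dihydro-1-benzofuran-3-carboxylate (trans, both enantiomers) | COc1cc([C@H]2Oc3c(OC)cc(Br)cc3[C@@H]2C(=O)OCC)cc(OC)c1O[Si](C(C)C)(C(C)C)C(C)C.COc1cc([C@@H]2Oc3c(OC)cc(Br)cc3[C@H]2C(=O)OCC)cc(OC)c1O[Si](C(C)C)(C(C)C)C(C)C
F3 | step 5 | (5-bromo-2-{[3,5-dimethoxy-4-(triisopropylsilyloxy)benzyl]oxy}-3-methoxyphenyl)magnesium chloride | COc1cc(Br)cc([Mg]Cl)c1OCc1cc(OC)c(O[Si](C(C)C)(C(C)C)C(C)C)c(OC)c1
F4 | step 5 | ethyl 2-(5-bromo-2-{[3,5-dimethoxy-4-(triisopropylsilyloxy)benzyl]oxy}-3-methoxyphenyl)-2-oxoacetate | CCOC(=O)C(=O)c1cc(Br)cc(OC)c1OCc1cc(OC)c(O[Si](C(C)C)(C(C)C)C(C)C)c(OC)c1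
F5 | step 5 | ethyl 2-(5-bromo-2-{[3,5-dimethoxy-4-(triisopropylsilyloxy)benzyl]oxy}-3-methoxyphenyl)-2-[2-(4-methylbenzenesulfonyl)hydrazinylidene]acetate | CCOC(=O)C(=NNS(=O)(=O)c1ccc(C)cc1)c1cc(Br)cc(OC)c1OCc1cc(OC)c(O[Si](C(C)C)(C(C)C)C(C)C)c(OC)c1
F6 | step 8 | [(2S,3R)-5-bromo-2-[3,5-dimethoxy-4-(triisopropylsilyloxy)phenyl]-7-methoxy-2,3-dihydro-1-benzofuran-3-yl]methanol | COc1cc([C@H]2Oc3c(OC)cc(Br)cc3[C@@H]2CO)cc(OC)c1O[Si](C(C)C)(C(C)C)C(C)C
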